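**Plan**

1. Numbering: C1 = CH–O(ester), C2=C3, C4 = sp2 fusion carbon, C5 = vinylic CH, C6 = C=O, C7 = CH–OH, C8 = CH2, C9 = quaternary C–CH3, C10 = CH–CH3; ring A = C1–C2–C3–C4–C9–C10, ring B = C4–C5–C6–C7–C8–C9; β = the face of the C9 methyl.
2. Cuts: the C1–O ester bond, which releases (2E,4E,6R)-6-hydroxy-6-methylocta-2,4-dienoic acid, and in ring A the bonds C1–C2 and C2–C3, so that C2 is taken out as a carbene carbon.
3. Enabling feature: ring A is the cyclopentene ring (C1, C3, C4, C9, C10) of a Hajos–Parrish hydrindadienone plus the single carbon C2, which sits between the allylic C1–O carbon and C3 and is conjugated through C4=C5 with the C6 ketone. This is the 2-bromoallyl pattern that a gem-dibromocyclopropane gives on opening.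
4. Forward: ring B and the five-membered ring come from (S)-Hajos–Parrish ketone; the C10 methyl, the C1=C3 alkene and the C7 oxygen are added; CBr2 insertion then enlarges the five-membered ring to ring A; last, the acid is joined at C1, the C2 bromine is removed and C7–OH is unmasked.
5. Stereochemistry: C9 from the Hajos–Parrish ketone; C10 by hydrogenation anti to the C9 methyl; C7 by epoxidation anti to that methyl; C1 by α-face bromide return followed by SN2 inversion; the side-chain carbinol from (S)-2-methylglycidol.

Key step: step 7

Remark on the chemistry: the opening of adduct 14 is assumed to need more heat than a plain 6,6-dibromobicyclo[3.1.0]hexane, because the allyl cation is conjugated to an enone; hence the toluene stage in step 7.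

**Step 1**
Reactants: 1 (S)-Hajos–Parrish ketone; 2 methyltriphenylphosphonium bromide
Product: 3 10-methylene enone
Conditions: 2 (1.1 equiv), KOtBu, THF, 0 °C → rt
Reagents that add atoms: methyltriphenylphosphonium bromide 2, C[P+](c1ccccc1)(c1ccccc1)c1ccccc1.[Br-]
Why: Wittig methylenation: the unconjugated cyclopentanone carbonyl (C10) is more electrophilic than the conjugated C6 carbonyl, so one equivalent of ylide should react at C10 only; no stereocentre is formed and C9 is untouched.

**Step 2**
Reactants: 3 10-methylene enone
Product: 4 9β,10β-dimethyl enone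
Conditions: H2 (1 atm), RhCl(PPh3)3 (5 mol %), PhH–EtOH, rt
Reagents that add atoms: none
Why: Homogeneous hydrogenation with Wilkinson's catalyst reduces the 1,1-disubstituted exocyclic alkene and spares the trisubstituted conjugated C4=C5 bond (as in carvone to dihydrocarvone); hydrogen is delivered to the α face, away from the adjacent C9 methyl, so the new C10 methyl is β, cis to it.

**Step 3**
Reactants: 4 9β,10β-dimethyl enone
Product: 5 linear dienone
Conditions: chloranil (1.3 equiv), t-BuOH, reflux
Reagents that add atoms: none
Why: Quinone dehydrogenation of an enone to the linear dienone (the Δ4-3-ketone to Δ4,6-dienone reaction of steroids): the dienol formed through the only γ-hydrogens (C3, since C9 is quaternary) gives up hydride from C1, which places the new alkene at C1=C3 without touching C9 or C10.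

**Step 4**
Reactants: 5 linear dienone
Product: 9 7α-hydroxy dienone, via lithium trienolate 6 (not isolated), via silyl trienol ether 7 (not isolated), via 7α-silyloxy dienone 8 (not isolated)
Conditions: LDA, THF, −78 °C; TMSCl; then mCPBA, NaHCO3, CH2Cl2, −20 °C; 1 M HCl, THF
Reagents that add atoms: 3-chloroperoxybenzoic acid (mCPBA), OOC(=O)c1cccc(Cl)c1
Why: Rubottom oxidation: kinetic deprotonation takes the α′ hydrogen at C7, the silyl enol ether bond C6=C7 is the most electron-rich alkene and is epoxidised from the α face, anti to the pseudoaxial C9 methyl that lies 1,3 to C7, and silyl migration followed by acid work-up leaves the 7α (equatorial) alcohol.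

**Step 5**
Reactants: 9 7α-hydroxy dienone
Product: 10 7α-TBS-oxy dienone
Conditions: TBSCl, imidazole, DMF, rt
Reagents that add atoms: tert-butyldimethylsilyl chloride, CC(C)(C)[Si](C)(C)Cl
Why: Standard silylation of a secondary alcohol; the silyl ether protects the α-ketol from carbene O–H insertion in step 7 and from enolisation-driven side reactions in steps 12 and 13, and no stereocentre is touched.

**Step 6**
Reactants: 11 phenylmercury(II) chloride; 12 bromoform
Product: 13 phenyl(tribromomethyl)mercury
Conditions: KOtBu, PhH, 0–10 °C
Reagents that add atoms: bromoform 12, BrC(Br)Br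
Why: Seyferth preparation of the carbene-transfer reagent: tert-butoxide deprotonates bromoform and the tribromomethyl anion displaces chloride at mercury faster than it loses bromide at this temperature.

**Step 7**
Reactants: 10 7α-TBS-oxy dienone; 13 phenyl(tribromomethyl)mercury
Product: 15 1α,2-dibromo dienone, via dibromocyclopropane adduct 14 (not isolated)
Conditions: 13 (1.5 equiv), PhH, 80 °C; then PhMe, 110 °C
Reagents that add atoms: phenyl(tribromomethyl)mercury 13, BrC(Br)(Br)[Hg]c1ccccc1
Why: At 80 °C 13 extrudes phenylmercury bromide and transfers free dibromocarbene under neutral conditions (no enolate, so C7 and C10 cannot epimerise), and the electrophilic carbene adds in a concerted [2+1] cheletropic fashion to C1=C3 to close the cyclopropane of 14. The closest known reactions are dihalocarbene additions to the γ,δ-bond of linear dienones (steroidal 4,6-dien-3-ones) and the thermal rearrangement of 6,6-dibromobicyclo[3.1.0]hexanes to 2,3-dibromocyclohexenes. Ring A is not made by a new cyclisation but by ring enlargement: strain-driven disrotatory 2π-electrocyclic cleavage of the shared C1–C3 bond with loss of the endo bromide (Woodward–Hoffmann–DePuy rule) turns the bicyclo[3.1.0]hexane into a six-membered 2-bromoallyl cation, the net result being the new bonds C1–C2 and C2–C3. The one new stereocentre, C1, is set by collapse of the contact ion pair: the endo bromide leaves on the α face, the face the carbene entered anti to the β methyls at C9 and C10, and returns on that face to give the 1α bromide. Site selectivity (C1=C3 over C4=C5) rests on the carbonyl, which deactivates the α,β-alkene, and on the quaternary C9 that shields it; regioselectivity of bromide return (C1, not C3) rests on the conjugation C2=C3–C4=C5–C6=O that only the C1 bromide keeps, the doubly allylic C3 bromide being able to re-ionise and correct itself.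

**Step 8**
Reactants: 16 (S)-2-methylglycidol; 17 methylmagnesium bromide
Product: 18 (R)-2-methylbutane-1,2-diol
Conditions: 17 (3 equiv), CuI (10 mol %), THF, −30 → 0 °C; aq. NH4Cl
Reagents that add atoms: methylmagnesium bromide 17, C[Mg]Br
Why: Copper-catalysed Grignard opening of a 2,2-disubstituted epoxide at its unsubstituted CH2 terminus (SN2); the tertiary C–O bond is not broken, so the carbinol centre is retained and becomes (R) only through the change in CIP priorities.

**Step 9**
Reactants: 18 (R)-2-methylbutane-1,2-diol
Product: 19 (R)-2-hydroxy-2-methylbutanal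
Conditions: IBX (1.3 equiv), EtOAc, 75 °C; filter, use crude
Reagents that add atoms: none
Why: IBX oxidation of the primary alcohol; IBX does not cleave 1,2-diols and cannot oxidise the tertiary carbinol, and the quaternary α-carbon cannot epimerise.

**Step 10**
Reactants: 19 (R)-2-hydroxy-2-methylbutanal; 20 triethyl (E)-4-phosphonocrotonate
Product: 21 ethyl (2E,4E,6R)-6-hydroxy-6-methylocta-2,4-dienoate
Conditions: 20, LiHMDS, THF, −78 °C; then 19, −78 → 0 °C
Reagents that add atoms: triethyl (E)-4-phosphonocrotonate 20, CCOC(=O)/C=C/CP(=O)(OCC)OCC
Why: Vinylogous Horner–Wadsworth–Emmons olefination; the stabilised phosphonate anion is not basic enough to deprotonate the tertiary alcohol, the 2E geometry comes with the reagent and the new 4E bond from the usual E-selective elimination with an α-branched aldehyde.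

**Step 11**
Reactants: 21 ethyl (2E,4E,6R)-6-hydroxy-6-methylocta-2,4-dienoate
Product: 22 (2E,4E,6R)-6-hydroxy-6-methylocta-2,4-dienoic acid
Conditions: LiOH, THF–H2O, rt; then 1 M HCl to pH 3, 0 °C
Reagents that add atoms: lithium hydroxide, [Li+].[OH-]
Why: Ester saponification; the tertiary carbinol and the diene are inert to aqueous hydroxide (no retro-aldol is possible, because C5 is sp2) and brief cold acidification avoids ionisation of the carbinol.

**Step 12**
Reactants: 15 1α,2-dibromo dienone; 22 (2E,4E,6R)-6-hydroxy-6-methylocta-2,4-dienoic acid
Product: 24 2-bromo 1β-ester, via caesium carboxylate 23 (not isolated)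
Conditions: 22 (1.5 equiv), Cs2CO3, DMF, rt; then 15, rt
Reagents that add atoms: acid 22 (as its caesium salt 23), CC[C@@](C)(O)/C=C/C=C/C(=O)O
Why: SN2 displacement of an allylic bromide by a caesium carboxylate in DMF with inversion: the carboxylate attacks C1 from the β face, anti to the α bromide, so the ester ends up cis to the C9 and C10 methyls, while C2 (sp2, brominated) and C3 (γ to the carbonyl) are not electrophilic positions, which disfavours SN2′ and addition–elimination.

**Step 13**
Reactants: 24 2-bromo 1β-ester
Product: 25 7-O-TBS ether of the target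
Conditions: Pd(OAc)2 (5 mol %), PPh3 (15 mol %), HCO2H (1.1 equiv), Et3N (2 equiv), DMF, 40 °C
Reagents that add atoms: none
Why: Palladium-catalysed formate hydrodebromination: Pd(0) should insert into the C2–Br bond, a doubly vinylogous acyl bromide, faster than it ionises the hindered allylic ester, formate gives the palladium hydride by loss of CO2 and reductive elimination forms C2–H; formic acid is kept near one equivalent so that no hydride remains for allylic hydrogenolysis.

**Step 14**
Reactants: 25 7-O-TBS ether of the target
Product: 26 CNP0260852.1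
Conditions: HF·pyridine, pyridine–THF, 0 °C → rt
Reagents that add atoms: none
Why: Buffered fluoride desilylation without base, so the α-ketol at C6/C7, the ε-hydrogen at C1 and the ester are not exposed to enolisation, acyl migration or elimination, and the tertiary carbinol, deactivated by the dienoate, should not ionise.

**Compound list**

1 | (S)-Hajos–Parrish ketone, (7aS)-7a-methyl-2,3,7,7a-tetrahydro-1H-indene-1,5(6H)-dione | O=C1C=C2CCC(=O)[C@@]2(C)CC1 | starting material
2 | methyltriphenylphosphonium bromide | C[P+](c1ccccc1)(c1ccccc1)c1ccccc1.[Br-] | starting material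
3 | 10-methylene enone: 7a-methyl-1-methylidene-1,2,3,6,7,7a-hexahydro-5H-inden-5-one, C9 as in 1 | O=C1C=C2CCC(=C)[C@@]2(C)CC1 | intermediate
4 | 9β,10β-dimethyl enone: cis-1,7a-dimethyl-1,2,3,6,7,7a-hexahydro-5H-inden-5-one | O=C1C=C2CC[C@H](C)[C@@]2(C)CC1 | intermediate
5 | linear dienone (C1=C3, C4=C5, C6=O; 9β,10β-dimethyl) | O=C1C=C2C=C[C@H](C)[C@@]2(C)CC1 | intermediate
6 | lithium trienolate of 5 (C6–OLi, C6=C7) | [Li+].[O-]C1C=C2C=C[C@H](C)[C@@]2(C)CC=1 | intermediate
7 | trimethylsilyl trienol ether of 5 | C[Si](C)(C)OC1C=C2C=C[C@H](C)[C@@]2(C)CC=1 | intermediate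
8 | 7α-trimethylsilyloxy dienone | O=C1C=C2C=C[C@H](C)[C@@]2(C)C[C@H]1O[Si](C)(C)C | intermediate
9 | 7α-hydroxy dienone | O=C1C=C2C=C[C@H](C)[C@@]2(C)C[C@H]1O | intermediate
10 | 7α-(tert-butyldimethylsilyloxy) dienone, precursor of the key step | O=C1C=C2C=C[C@H](C)[C@@]2(C)C[C@H]1O[Si](C)(C)C(C)(C)C | intermediate
11 | phenylmercury(II) chloride | Cl[Hg]c1ccccc1 | starting material
12 | bromoform | BrC(Br)Br | starting material
13 | phenyl(tribromomethyl)mercury | BrC(Br)(Br)[Hg]c1ccccc1 | intermediate
14 | gem-dibromocyclopropane adduct (CBr2 across C1/C3 on the α face) | O=C1C=C2[C@H]3C(Br)(Br)[C@H]3[C@H](C)[C@@]2(C)C[C@H]1O[Si](C)(C)C(C)(C)C | intermediate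
15 | ring-expanded 1α,2-dibromo dienone (7α-OTBS, 9β,10β-dimethyl) | Br[C@@H]1C(Br)=CC2=CC(=O)[C@H](O[Si](C)(C)C(C)(C)C)C[C@]2(C)[C@H]1C | intermediate
16 | (S)-2-methylglycidol | C[C@]1(CO)CO1 | starting material
17 | methylmagnesium bromide | C[Mg]Br | starting material
18 | (R)-2-methylbutane-1,2-diol | CC[C@@](C)(O)CO | intermediate
19 | (R)-2-hydroxy-2-methylbutanal | CC[C@@](C)(O)C=O | intermediate
20 | triethyl (E)-4-phosphonocrotonate | CCOC(=O)/C=C/CP(=O)(OCC)OCC | starting material
21 | ethyl (2E,4E,6R)-6-hydroxy-6-methylocta-2,4-dienoate | CC[C@@](C)(O)/C=C/C=C/C(=O)OCC | intermediate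
22 | (2E,4E,6R)-6-hydroxy-6-methylocta-2,4-dienoic acid | CC[C@@](C)(O)/C=C/C=C/C(=O)O | intermediate
23 | caesium (2E,4E,6R)-6-hydroxy-6-methylocta-2,4-dienoate | CC[C@@](C)(O)/C=C/C=C/C(=O)[O-].[Cs+] | intermediate
24 | 2-bromo 1β-ester (7α-OTBS) | CC[C@@](C)(O)/C=C/C=C/C(=O)O[C@H]1C(Br)=CC2=CC(=O)[C@H](O[Si](C)(C)C(C)(C)C)C[C@]2(C)[C@H]1C | intermediate
25 | 7-O-TBS ether of the target | CC[C@@](C)(O)/C=C/C=C/C(=O)O[C@H]1C=CC2=CC(=O)[C@H](O[Si](C)(C)C(C)(C)C)C[C@]2(C)[C@H]1C | intermediate
26 | CNP0260852.1 | CC[C@@](C)(O)/C=C/C=C/C(=O)O[C@H]1C=CC2=CC(=O)[C@H](O)C[C@]2(C)[C@H]1C | target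

**Totals**

Total step count: 14 (core 1–5 and 7, reagent 6, acid 8–11, endgame 12–14).
Longest linear sequence: 9 steps (1, 2, 3, 4, 5, 7, 12, 13, 14).

**Steps most likely to fail**

Step 7. The carbene may react too slowly with the electron-poor diene, the opening may stall at the cyclopropane, bromide may return at C3 or on the β face, or the ion pair may lose HBr toward a cross-conjugated trienone. The fallback sets out from 10 (with bromoform 12) and returns at 15. The cyclopropane is built by an anionic Michael-initiated ring closure instead of a free carbene (CHBr3, 50 % NaOH, benzyltriethylammonium chloride, CH2Cl2, 0 °C). The tribromomethyl anion adds in 1,6-fashion at C1, the only open acceptor terminus because C4 is fully substituted, and the dienolate closes from C3 onto the CBr3 carbon with loss of bromide. This gives the same adduct 14, which can be isolated at 0 °C and is then opened in a separate operation in hot toluene, so that addition and opening are optimised independently (new compounds: none F0).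

Step 12. Inversion may be eroded because liberated bromide exchanges with unreacted 15 and the epimeric bromide is then displaced from the open α face; the β-face trajectory past the C9 methyl may also be slow enough for ionisation or elimination to compete. The fallback sets out from 15 and returns at 24. Silver-assisted hydrolysis (Ag2CO3, aqueous acetone) lets water capture the allyl cation at C1 from the open α face to give the 1α-hydroxy 2-bromo dienone F1. Mitsunobu esterification with 22 (PPh3, DIAD, toluene, 0 °C) then inverts C1 with no halide ion in the flask and gives 24.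

Step 13. Pd(0) may ionise the allylic C1 ester, with hydride capture and loss of the side chain or scrambling at C1, and the C2–palladium species may add to the dienoate. The fallback sets out from 15 and returns at 25; it removes the bromine while C1 carries a free hydroxyl. Caesium formate in DMF displaces the bromide with inversion to give the 1β-formyloxy 2-bromo dienone F2. Mild methanolysis (KHCO3, MeOH, 0 °C) gives the 1β-hydroxy 2-bromo dienone F3. The same formate/palladium hydrodebromination, now without an ionisable ester, gives the 1β-hydroxy dienone F4. Yamaguchi esterification with 22 (2,4,6-trichlorobenzoyl chloride, Et3N; then DMAP), which acylates with retention at C1, gives 25.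

**Further compounds**

F0 | step 7 | none | none
F1 | step 12 | 1α-hydroxy-2-bromo-7α-TBS-oxy dienone | O[C@@H]1C(Br)=CC2=CC(=O)[C@H](O[Si](C)(C)C(C)(C)C)C[C@]2(C)[C@H]1C
F2 | step 13 | 1β-formyloxy-2-bromo-7α-TBS-oxy dienone | O=CO[C@H]1C(Br)=CC2=CC(=O)[C@H](O[Si](C)(C)C(C)(C)C)C[C@]2(C)[C@H]1C
F3 | step 13 | 1β-hydroxy-2-bromo-7α-TBS-oxy dienone | O[C@H]1C(Br)=CC2=CC(=O)[C@H](O[Si](C)(C)C(C)(C)C)C[C@]2(C)[C@H]1C
F4 | step 13 | 1β-hydroxy-7α-TBS-oxy dienone | O[C@H]1C=CC2=CC(=O)[C@H](O[Si](C)(C)C(C)(C)C)C[C@]2(C)[C@H]1C
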